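**Retrosynthetic overview**

1. The cinnamate ester C–O bond is made last, by Mitsunobu union of (E)-ferulic acid with the primary alcohol (2S,3R,4R)-5'-methoxylariciresinol; the alcohol comes from the matching oxolane-3-carboxylic acid by borane reduction.
2. That acid is the hydrogenolysis product of a cis-fused bicyclic γ-aryl lactone. Its lactone ring (C3–C(=O)–O–CH(Ar)–C4) is not in the target: it is built on purpose, locks the 3,4-cis relation, carries the face-directing stereocentre, and is cut at its benzylic C–O bond to leave the C4 benzyl group and the C3 carboxyl.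
3. Key disconnection: the oxolane is split into its C2–O1–C5 triad (a non-stabilised carbonyl ylide from 4-O-benzylsyringaldehyde and (trimethylsilyl)methanol) and its C3–C4 bond (the C=C of an (S)-5-aryl-furan-2(5H)-one from O-benzylvanillin and methyl propiolate). One [3+2] cycloaddition forms C2–C3 and C5–C4 and sets all three oxolane stereocentres.
4. Enabling feature: ring oxygen O1 is flanked by a benzylic carbon (C2, electron-rich syringyl) and an unsubstituted CH2 (C5), an ylide-ready C–O–C unit; beside it, the vicinal cis carbon substituents on C3 and C4 map onto an electron-poor Z-alkene held in a lactone.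
5. Ring order: temporary butenolide first, oxolane second (built onto it), butenolide ring opened third.

Key step: step 5

Remark on the chemistry: the target is read as (2S,3R,4R), with the C2 aryl group trans to the C3 acyloxymethyl group and the C3 and C4 carbon substituents cis (oxolane numbered O1, C2 aryl, C3, C4 benzyl, C5 H2). In step 1 the ligand antipode is specified by the aldehyde face it must deliver to, since both antipodes are available.

**Route**

Step 1
Reactants: 1 4-(benzyloxy)-3-methoxybenzaldehyde; 2 methyl propiolate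
Product: 4 methyl (R)-4-[4-(benzyloxy)-3-methoxyphenyl]-4-hydroxybut-2-ynoate, via methylzinc alkynide 3 (not isolated)
Conditions: Me2Zn (3 equiv), ProPhenol ligand (2,6-bis{[2-(hydroxydiphenylmethyl)pyrrolidin-1-yl]methyl}-4-methylphenol, 10 mol %, antipode for Si-face delivery), Ph3PO (20 mol %), toluene, 0–4 °C; aq. NH4Cl
Reagents that add atoms: none
Why: Catalytic asymmetric alkynylation of an aryl aldehyde: the zinc alkynide formed from 2 and Me2Zn adds inside the chiral dinuclear zinc–ProPhenol pocket, and delivery to the Si face should set the (R)-carbinol.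

Step 2
Reactants: 4 methyl (R)-4-[4-(benzyloxy)-3-methoxyphenyl]-4-hydroxybut-2-ynoate
Product: 6 (S)-5-[4-(benzyloxy)-3-methoxyphenyl]furan-2(5H)-one, via cis-hydroxy enoate 5 (not isolated)
Conditions: H2 (1 atm), Pd/CaCO3 poisoned with Pb(OAc)2 (Lindlar catalyst), quinoline, EtOAc, rt; then PPTS (cat.), CH2Cl2, rt
Reagents that add atoms: none
Why: Lindlar syn-semihydrogenation gives the Z-enoate, which lactonises by intramolecular transesterification; the poisoned catalyst should spare the benzyl ether and the carbinol, and the stereocentre is untouched (its descriptor changes from R to S only because alkynyl outranks aryl and alkenyl does not).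

Step 3
Reactants: 7 4-(benzyloxy)-3,5-dimethoxybenzaldehyde; 8 (trimethylsilyl)methanol (2.5 equiv)
Product: 9 4-(benzyloxy)-3,5-dimethoxybenzaldehyde bis[(trimethylsilyl)methyl] acetal
Conditions: PPTS (cat.), benzene, reflux, Dean–Stark trap
Reagents that add atoms: none
Why: Acid-catalysed acetalisation of an aryl aldehyde with a primary alcohol, driven by azeotropic removal of water.

Step 4
Reactants: 9 4-(benzyloxy)-3,5-dimethoxybenzaldehyde bis[(trimethylsilyl)methyl] acetal
Product: 10 2-(benzyloxy)-5-{chloro[(trimethylsilyl)methoxy]methyl}-1,3-dimethoxybenzene (racemic α-chloro ether)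
Conditions: AcCl (1.2 equiv), SOCl2 (cat.), CH2Cl2, 0 °C to rt; volatiles removed in vacuo; used crude at once
Reagents that add atoms: acetyl chloride, CC(=O)Cl
Why: Acetal–acyl chloride exchange: ionisation to the aryl-stabilised oxocarbenium ion and capture by chloride should give the α-chloro ether while one alkoxy group leaves as its acetate.

Step 5
Reactants: 10 2-(benzyloxy)-5-{chloro[(trimethylsilyl)methoxy]methyl}-1,3-dimethoxybenzene (1.5 equiv, added slowly); 6 (S)-5-[4-(benzyloxy)-3-methoxyphenyl]furan-2(5H)-one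
Product: 12 (3S,3aR,6S,6aS)-3-[4-(benzyloxy)-3-methoxyphenyl]-6-[4-(benzyloxy)-3,5-dimethoxyphenyl]tetrahydro-1H,3H-furo[3,4-c]furan-1-one, via carbonyl ylide 11 (not isolated)
Conditions: CsF (3 equiv, dried), MeCN, 0 °C to rt
Reagents that add atoms: none
Why: Fluoride attacks silicon of 10 as the benzylic C–Cl bond ionises to the aryl-stabilised oxocarbenium ion, a silicon-based 1,3-elimination that unmasks the non-stabilised carbonyl ylide 11, which is trapped in a concerted suprafacial 1,3-dipolar [3+2] cycloaddition by the electron-poor C=C of 6; the closest known reaction types are the CsF-triggered generation of carbonyl ylides from 1-chloroalkyl (trimethylsilyl)methyl ethers with capture by acrylate-type alkenes, and the anti-selective dipolar cycloadditions of 5-substituted furan-2(5H)-ones. The oxolane ring is closed by intermolecular [3+2] annulation in which both C–C bonds (benzylic ylide carbon to the lactone α-carbon, ylide CH2 to the lactone β-carbon) form in one event. The two ring-fusion centres must be cis because the dipolarophile is a Z-alkene held in a five-membered ring and the addition is suprafacial, and their absolute sense should follow from attack on the face anti to the γ-aryl group of 6. The syringyl-bearing centre is set by the exo transition state with the aryl group in the outward position of the ylide, which places it on the convex face, trans to the lactone carbonyl. The step needs regio-, facial and exo selectivity: the first is secured by the polarisation of 11 (largest HOMO coefficient and least hindrance at the unsubstituted CH2 terminus, which pairs with the electrophilic β-carbon), the second by the γ-aryl group, the third by the bowl shape of the forming cis-fused bicycle. Slow addition of 10 at 0 °C keeps the ylide concentration low and limits the exposure of 6 to basic fluoride.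

Step 6
Reactants: 12 (3S,3aR,6S,6aS)-3-[4-(benzyloxy)-3-methoxyphenyl]-6-[4-(benzyloxy)-3,5-dimethoxyphenyl]tetrahydro-1H,3H-furo[3,4-c]furan-1-one
Product: 13 (2S,3S,4R)-2-(4-hydroxy-3,5-dimethoxyphenyl)-4-(4-hydroxy-3-methoxybenzyl)tetrahydrofuran-3-carboxylic acid
Conditions: H2 (1 atm), 10% Pd/C, EtOAc–EtOH, rt, monitored and stopped when the lactone is consumed
Reagents that add atoms: none
Why: Catalytic hydrogenolysis: the two aryl benzyl ethers and the benzylic acyloxy C–O bond of the lactone (better leaving group, para-oxygen activated) should cleave faster than the benzylic dialkyl ether C2–O1 of the oxolane; the lactone benzylic carbon becomes the CH2 of the C4 benzyl group and no retained stereocentre is touched.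

Step 7
Reactants: 13 (2S,3S,4R)-2-(4-hydroxy-3,5-dimethoxyphenyl)-4-(4-hydroxy-3-methoxybenzyl)tetrahydrofuran-3-carboxylic acid
Product: 14 4-[(2S,3R,4R)-4-(4-hydroxy-3-methoxybenzyl)-3-(hydroxymethyl)tetrahydrofuran-2-yl]-2,6-dimethoxyphenol
Conditions: BH3·THF (5 equiv), THF, 0 °C to rt; then aq. NH4Cl
Reagents that add atoms: none
Why: Chemoselective borane reduction of a carboxylic acid through its acyloxyborane; the medium is non-basic, so the C3 centre next to the carboxyl should keep its cis relation to C4, and the phenols are only masked as borates until work-up.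

Step 8
Reactants: 14 4-[(2S,3R,4R)-4-(4-hydroxy-3-methoxybenzyl)-3-(hydroxymethyl)tetrahydrofuran-2-yl]-2,6-dimethoxyphenol; 15 (E)-ferulic acid
Product: 16 [(2S,3R,4R)-2-(4-hydroxy-3,5-dimethoxyphenyl)-4-(4-hydroxy-3-methoxybenzyl)tetrahydrofuran-3-yl]methyl (E)-3-(4-hydroxy-3-methoxyphenyl)acrylate
Conditions: PPh3 (1.3 equiv), DIAD (1.3 equiv), THF, 0 °C to rt
Reagents that add atoms: none
Why: Chemoselective Mitsunobu esterification of a phenolic acid with a phenolic alcohol: the carboxylic acid (pKa about 4.5) protonates the betaine in preference to the phenols (pKa about 10), and its carboxylate should displace the alkoxyphosphonium ion of the only aliphatic alcohol; the carbinol carbon is primary, so no stereocentre is involved, and the E-alkene is untouched.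

**Compound list**

1 | 4-(benzyloxy)-3-methoxybenzaldehyde | O=Cc1ccc(OCc2ccccc2)c(OC)c1 | starting material
2 | methyl propiolate | C#CC(=O)OC | starting material
3 | methyl 3-(methylzincio)propiolate (methylzinc alkynide, not isolated) | COC(=O)C#C[Zn]C | intermediate
4 | methyl (R)-4-[4-(benzyloxy)-3-methoxyphenyl]-4-hydroxybut-2-ynoate | COC(=O)C#C[C@@H](c1ccc(OCc2ccccc2)c(OC)c1)O | intermediate
5 | methyl (S,Z)-4-[4-(benzyloxy)-3-methoxyphenyl]-4-hydroxybut-2-enoate (not isolated) | COC(=O)/C=C\[C@@H](c1ccc(OCc2ccccc2)c(OC)c1)O | intermediate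
6 | (S)-5-[4-(benzyloxy)-3-methoxyphenyl]furan-2(5H)-one | O=C1C=C[C@@H](c2ccc(OCc3ccccc3)c(OC)c2)O1 | intermediate
7 | 4-(benzyloxy)-3,5-dimethoxybenzaldehyde | O=Cc1cc(OC)c(OCc2ccccc2)c(OC)c1 | starting material
8 | (trimethylsilyl)methanol | C[Si](C)(C)CO | starting material
9 | 4-(benzyloxy)-3,5-dimethoxybenzaldehyde bis[(trimethylsilyl)methyl] acetal | COc1cc(C(OC[Si](C)(C)C)OC[Si](C)(C)C)cc(OC)c1OCc1ccccc1 | intermediate
10 | 2-(benzyloxy)-5-{chloro[(trimethylsilyl)methoxy]methyl}-1,3-dimethoxybenzene (racemic) | COc1cc(C(Cl)OC[Si](C)(C)C)cc(OC)c1OCc1ccccc1 | intermediate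
11 | [4-(benzyloxy)-3,5-dimethoxybenzylidene]oxonium methylide (carbonyl ylide, not isolated) | [CH2-][O+]=Cc1cc(OC)c(OCc2ccccc2)c(OC)c1 | intermediate
12 | (3S,3aR,6S,6aS)-3-[4-(benzyloxy)-3-methoxyphenyl]-6-[4-(benzyloxy)-3,5-dimethoxyphenyl]tetrahydro-1H,3H-furo[3,4-c]furan-1-one | O=C1[C@H]2[C@@H]([C@@H](c3ccc(OCc4ccccc4)c(OC)c3)O1)CO[C@@H]2c2cc(OC)c(OCc3ccccc3)c(OC)c2 | intermediate
13 | (2S,3S,4R)-2-(4-hydroxy-3,5-dimethoxyphenyl)-4-(4-hydroxy-3-methoxybenzyl)tetrahydrofuran-3-carboxylic acid | OC(=O)[C@H]1[C@@H](Cc2ccc(O)c(OC)c2)CO[C@@H]1c1cc(OC)c(O)c(OC)c1 | intermediate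
14 | 4-[(2S,3R,4R)-4-(4-hydroxy-3-methoxybenzyl)-3-(hydroxymethyl)tetrahydrofuran-2-yl]-2,6-dimethoxyphenol | OC[C@H]1[C@@H](Cc2ccc(O)c(OC)c2)CO[C@@H]1c1cc(OC)c(O)c(OC)c1 | intermediate
15 | (E)-ferulic acid | COc1cc(/C=C/C(=O)O)ccc1O | starting material
16 | [(2S,3R,4R)-2-(4-hydroxy-3,5-dimethoxyphenyl)-4-(4-hydroxy-3-methoxybenzyl)tetrahydrofuran-3-yl]methyl (E)-3-(4-hydroxy-3-methoxyphenyl)acrylate | COc1cc(/C=C/C(=O)OC[C@H]2[C@@H](Cc3ccc(O)c(OC)c3)CO[C@@H]2c2cc(OC)c(O)c(OC)c2)ccc1O | target

**Step count**

Total steps: 8. Longest linear sequence: 6 steps (steps 1, 2, 5, 6, 7, 8 from 1, or steps 3, 4, 5, 6, 7, 8 from 7).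

**Steps most likely to fail**

Step 5. What may go wrong: erosion of the enantiomeric purity of 6 by fluoride-mediated deprotonation at its benzylic γ-carbon (through the aromatic 2-oxidofuran) before the cycloaddition takes place. The fallback sets out from 10 and runs the same CsF-triggered cycloaddition with the configurationally more robust acetal butenolide (5S)-5-{[(1S,2R,5S)-2-isopropyl-5-methylcyclohexyl]oxy}furan-2(5H)-one F1, made from 5-hydroxyfuran-2(5H)-one and (+)-menthol (TsOH, benzene, reflux, then crystallisation). Anti addition to the alkoxy group should give the bicyclic acetal lactone F2, and any epimerised dipolarophile would lead to a separable diastereomer instead of the enantiomer. Acetal hydrolysis (TFA, H2O, THF) should give the hydroxy lactone F3. Its open aldehyde–carboxylate form takes up 4-(benzyloxy)-3-methoxyphenylmagnesium bromide F4 (from 1-(benzyloxy)-4-bromo-2-methoxybenzene and Mg in THF; 2.2 equiv, −40 °C), and acidification relactonises the γ-hydroxy acid to 12 together with its epimer at the aryl-bearing lactone carbon F5. The route is rejoined at 12; F5 need not be removed, because step 6 erases that centre.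

Step 6. What may go wrong: over-reduction by hydrogenolytic opening of the oxolane at its benzylic C2–O1 bond once the phenol is free, or stalling before the lactone C–O bond is cut. The fallback sets out from 12 and uses ionic hydrogenation (Et3SiH, TFA, CH2Cl2, 0 °C). Ionisation at the lactone benzylic carbon should be favoured because carboxylate is the better leaving group and the para-alkoxy group of the guaiacyl ring stabilises that cation better than the twisted para-alkoxy group of the syringyl ring. This should give (2S,3S,4R)-4-[4-(benzyloxy)-3-methoxybenzyl]-2-[4-(benzyloxy)-3,5-dimethoxyphenyl]tetrahydrofuran-3-carboxylic acid F6 with both benzyl ethers intact. A short, monitored debenzylation (H2, 10% Pd/C, EtOAc, rt), which needs much milder conditions than ether-ring hydrogenolysis, then rejoins the route at 13.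

Step 8. What may go wrong: loss of chemoselectivity through O-alkylation of a phenol by the alkoxyphosphonium ion, or sluggish reaction of the flanked primary alcohol. The fallback sets out from 14. Exhaustive silylation (TBSCl, imidazole, DMF) gives the tris(tert-butyldimethylsilyl) ether of 14 F7, and selective methanolysis of the alkyl silyl ether (PPTS, MeOH, rt) gives the bis(aryl silyl ether) with free primary alcohol F8. Ferulic acid 15 is converted through its bis-silylated form, tert-butyldimethylsilyl (E)-4-O-(tert-butyldimethylsilyl)ferulate F9 (TBSCl, imidazole, DMF; not isolated), into (E)-4-O-(tert-butyldimethylsilyl)ferulic acid F10 (K2CO3, aq. MeOH–THF). Steglich esterification of F8 with F10 (EDC·HCl, DMAP, CH2Cl2) gives the tris-silylated ester F11, and buffered desilylation (TBAF, AcOH, THF, 0 °C) rejoins the route at 16.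

**Further compounds**

F1 | step 5 | (5S)-5-{[(1S,2R,5S)-2-isopropyl-5-methylcyclohexyl]oxy}furan-2(5H)-one | O=C1C=C[C@@H](O[C@H]2C[C@@H](C)CC[C@@H]2C(C)C)O1
F2 | step 5 | (3S,3aR,6S,6aS)-6-[4-(benzyloxy)-3,5-dimethoxyphenyl]-3-{[(1S,2R,5S)-2-isopropyl-5-methylcyclohexyl]oxy}tetrahydro-1H,3H-furo[3,4-c]furan-1-one | O=C1[C@H]2[C@@H]([C@@H](O[C@H]3C[C@@H](C)CC[C@@H]3C(C)C)O1)CO[C@@H]2c2cc(OC)c(OCc3ccccc3)c(OC)c2
F3 | step 5 | (3aR,6S,6aS)-6-[4-(benzyloxy)-3,5-dimethoxyphenyl]-3-hydroxytetrahydro-1H,3H-furo[3,4-c]furan-1-one (anomer mixture) | O=C1[C@H]2[C@@H](C(O)O1)CO[C@@H]2c2cc(OC)c(OCc3ccccc3)c(OC)c2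
F4 | step 5 | 4-(benzyloxy)-3-methoxyphenylmagnesium bromide | COc1cc([Mg]Br)ccc1OCc1ccccc1
F5 | step 5 | (3R,3aR,6S,6aS)-3-[4-(benzyloxy)-3-methoxyphenyl]-6-[4-(benzyloxy)-3,5-dimethoxyphenyl]tetrahydro-1H,3H-furo[3,4-c]furan-1-one | O=C1[C@H]2[C@@H]([C@H](c3ccc(OCc4ccccc4)c(OC)c3)O1)CO[C@@H]2c2cc(OC)c(OCc3ccccc3)c(OC)c2
F6 | step 6 | (2S,3S,4R)-4-[4-(benzyloxy)-3-methoxybenzyl]-2-[4-(benzyloxy)-3,5-dimethoxyphenyl]tetrahydrofuran-3-carboxylic acid | OC(=O)[C@H]1[C@@H](Cc2ccc(OCc3ccccc3)c(OC)c2)CO[C@@H]1c1cc(OC)c(OCc2ccccc2)c(OC)c1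
F7 | step 8 | tris(tert-butyldimethylsilyl) ether of 14, (2S,3R,4R) | CC(C)(C)[Si](C)(C)OC[C@H]1[C@@H](Cc2ccc(O[Si](C)(C)C(C)(C)C)c(OC)c2)CO[C@@H]1c1cc(OC)c(O[Si](C)(C)C(C)(C)C)c(OC)c1
F8 | step 8 | bis(aryl tert-butyldimethylsilyl) ether of 14 with free primary alcohol, (2S,3R,4R) | OC[C@H]1[C@@H](Cc2ccc(O[Si](C)(C)C(C)(C)C)c(OC)c2)CO[C@@H]1c1cc(OC)c(O[Si](C)(C)C(C)(C)C)c(OC)c1
F9 | step 8 | tert-butyldimethylsilyl (E)-4-O-(tert-butyldimethylsilyl)ferulate | COc1cc(/C=C/C(=O)O[Si](C)(C)C(C)(C)C)ccc1O[Si](C)(C)C(C)(C)C
F10 | step 8 | (E)-4-O-(tert-butyldimethylsilyl)ferulic acid | COc1cc(/C=C/C(=O)O)ccc1O[Si](C)(C)C(C)(C)C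
F11 | step 8 | tris(tert-butyldimethylsilyl) ether of 16, (2S,3R,4R) | COc1cc(/C=C/C(=O)OC[C@H]2[C@@H](Cc3ccc(O[Si](C)(C)C(C)(C)C)c(OC)c3)CO[C@@H]2c2cc(OC)c(O[Si](C)(C)C(C)(C)C)c(OC)c2)ccc1O[Si](C)(C)C(C)(C)C
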